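In a one-step world of electrophile plus nucleophile to product, each nucleophile makes one product. The yield in percent of the electrophile charged therefore has a ceiling equal to the nucleophile equivalents, here 80.0 %, with the nucleophile as limiting reagent.

| setting | autumn | midnight | flask |
|---|---|---|---|
| electrophile | 0.54 M | 1.2 M | 0.80 M |
| nucleophile | 0.80 equiv | 0.80 equiv | 0.800 equiv |
| gas | 29 mM (held) | 29 mM (held) | 29 mM (held) |
| remark | run made earlier | run made earlier |  |
| time |  |  | 10 min |

| run | time / min | product / % |
|---|---|---|
| autumn | 0.833 | 59.8 |
| autumn | 1.33 | 66.7 |
| autumn | 2.00 | 71.6 |
| autumn | 4.00 | 76.8 |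
| autumn | 6.00 | 78.8 |
| autumn | 10.0 | 80.3 |
| midnight | 0.833 | 63.3 |
| midnight | 1.33 | 69.5 |
| midnight | 2.00 | 73.3 |
| midnight | 4.00 | 77.8 |
| midnight | 6.00 | 79.1 |
| midnight | 10.0 | 79.6 |

(each reading ± 0.3 percentage points)

- the numbers in the tables scatter by 0.3 percentage points (one standard deviation)
- at the start none of the gas is in solution
- free base is what gas becomes in solution

* product at 10 min, in percent of the electrophile charged
* concentration of free base in solution at 10 min, in percent of saturation

I turn the nucleophile first. Both runs share the flask's ceiling, and their last readings stand 0.3 percentage points above it (autumn) and 0.4 points below it (midnight), against a scatter of 0.3 points.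

Next comes the electrophile. By hand, a second-order step would run 2.22 times faster at 1.2 M than at 0.54 M. Yet at 0.833 min the midnight reading leads the autumn one by just 3.5 points, so I give the flask, at 0.80 M, the same curve.

Time comes last. In the autumn run the gap under the ceiling falls from 8.4 points to 3.2 points between 2.00 min and 4.00 min, a mean decay constant read as 0.483 /min. Carried to 10 min, that leaves 0.18 points, so I commit to 79.8 %.

No reading shows free base. My reckoned rate at 10 min, 8.54 × 10⁻⁴ /min of the charge, is far below the autumn run's early mean of 0.718 /min. If free base is drawn off as product forms, I expect it close to saturation.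

The forecast gives 79.8 % and 12 %, “with free base well below saturation”. The flask gives 79.8 % and 99.9 %.

    gas ⇌ free base, rate k1*(csat - [free base]) (kL = 1.10 /s)
    acid set free + free base ⇌ salt of the base, settled at all times (K = 1.10 × 10⁵ /M)
    nucleophile + acid set free ⇌ protonated nucleophile, settled at all times (K = 13000 /M)
    electrophile + nucleophile → acid set free + product (k = 0.150 /M/s)

The flask's product stands 0.20 points under the ceiling, with 0.072 % of the nucleophile's own charge still unbound and 0.00120 M of protonated nucleophile at 10.0 min. In the neighbour charged with 0.480 equiv of nucleophile, the same reckoning puts the ceiling at 48.0 %. That neighbour gives 48.0 % at 10.0 min, with 0 % of its nucleophile and 52 % of its electrophile left.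

All runs stem from a simulated flask for an exercise, and the scatter is random.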